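Assumption: N,N-dimethylformamide and acetic acid are counted as starting materials because they supply skeletal carbon, and flavanones 10–13 are carried as 1:1 mixtures of C2 epimers because C2 loses its stereochemistry in step 8.

**Retrosynthetic overview**
- The target comes from a 2'-O-protected isoflav-3-ene by reagent-controlled syn hydroboration and oxidation, which sets the 3,4-trans pair; the phenol esters fall off in the same work-up.
- The isoflavene comes from an isoflavone (reduce, dehydrate), and the isoflavone from a flavanone by an oxidative 1,2-aryl shift of ring B from C2 to C3.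
- The pyran carbinol is set on the flavanone by Mn-salen epoxidation of the 2,2-dimethylchromene and benzylic hydrogenolysis.
- The flavanone comes from 2,4-dihydroxyacetophenone and a chromene aldehyde by condensation and oxa-Michael closure.
- Both halves come from resorcinol. Ring order: pyran ring on ring B, then ring C as a flavanone, then ring C rearranged to the isoflavonoid.

**Route**

Step 1
Reactants: 1 resorcinol; 2 N,N-dimethylformamide
Product: 4 2,4-dihydroxybenzaldehyde, via iminium chloride 3 (not isolated)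
Conditions: POCl3, DMF, MeCN, −15 → 25 °C; then H2O, 50 °C
Reagents that add atoms: water (O)
Why: Vilsmeier–Haack formylation; the chloroiminium ion attacks the position para to one OH and ortho to the other, and the iminium salt is hydrolysed to the aldehyde.

Step 2
Reactants: 4 2,4-dihydroxybenzaldehyde; 5 3-methylbut-2-enal
Product: 6 5-hydroxy-2,2-dimethyl-2H-chromene-6-carbaldehyde
Conditions: ethylenediammonium diacetate (10 mol%), xylene, 140 °C
Reagents that add atoms: none
Why: Knoevenagel-type condensation at the carbon between the two oxygens, then oxa-6π ring closure through the 4-OH; the chelated 2-OH stays free, which gives the angular chromene.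

Step 3
Reactants: 1 resorcinol; 7 acetic acid
Product: 8 1-(2,4-dihydroxyphenyl)ethanone
Conditions: ZnCl2, AcOH, 150 °C
Reagents that add atoms: none
Why: Nencki (Friedel–Crafts) acylation of resorcinol para to one OH.

Step 4
Reactants: 6 5-hydroxy-2,2-dimethyl-2H-chromene-6-carbaldehyde; 8 1-(2,4-dihydroxyphenyl)ethanone
Product: 10 (±)-7-hydroxy-2-(5-hydroxy-2,2-dimethyl-2H-chromen-6-yl)chroman-4-one, via chalcone 9 (not isolated)
Conditions: pyrrolidine (1 equiv), EtOH, 78 °C
Reagents that add atoms: none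
Why: Kabbe-type amine-mediated Claisen–Schmidt condensation (enamine/iminium) followed by oxa-Michael addition of the 2'-OH closes ring C; C2 forms as a racemate, which does not matter.

Step 5
Reactants: 10 (±)-7-hydroxy-2-(5-hydroxy-2,2-dimethyl-2H-chromen-6-yl)chroman-4-one
Product: 11 (±)-2-[2,2-dimethyl-5-(pivaloyloxy)-2H-chromen-6-yl]-4-oxochroman-7-yl pivalate
Conditions: PivCl, pyridine, DMAP (cat.), 0 → 25 °C
Reagents that add atoms: pivaloyl chloride (CC(C)(C)C(Cl)=O)
Why: DMAP-catalysed acylation of both phenols; the pivalates should survive peracid, hydrogenolysis, the iodine oxidant, NaBH4 and mild acid, and the 2'-ester later blocks pterocarpan closure.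

Step 6
Reactants: 11 (±)-2-[2,2-dimethyl-5-(pivaloyloxy)-2H-chromen-6-yl]-4-oxochroman-7-yl pivalate
Product: 12 (3R,4R)-3,4-epoxide of 11 on the dimethylpyran ring (C2 epimers of the chromanone 1:1)
Conditions: (R,R)-(salen)MnCl (5 mol%), mCPBA, N-methylmorpholine N-oxide, CH2Cl2, −78 °C
Reagents that add atoms: m-chloroperbenzoic acid (OOC(=O)c1cccc(Cl)c1)
Why: Jacobsen–Katsuki epoxidation with chloro[(R,R)-N,N'-bis(3,5-di-tert-butylsalicylidene)cyclohexane-1,2-diaminato]manganese (trivalent manganese); 2,2-dimethylchromenes are its best substrates and the (R,R) catalyst gives the (3R,4R)-epoxide under catalyst control, while the ketone and the esters are inert at −78 °C.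

Step 7
Reactants: 12 (3R,4R)-epoxide
Product: 13 2-[(3R)-3-hydroxy-2,2-dimethyl-5-(pivaloyloxy)chroman-6-yl]-4-oxochroman-7-yl pivalate (C2 epimers 1:1)
Conditions: H2 (1 atm), Pd/C (10%), EtOAc, 25 °C
Reagents that add atoms: none
Why: Heterogeneous hydrogenolysis cleaves only the benzylic C4–O bond of the epoxide, so the C3–O bond and its (R) configuration are untouched; the aryl ketone and the cyclic benzylic ether of the flavanone react much more slowly.

Step 8
Reactants: 13 flavanone carbinol (C2 epimers)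
Product: 14 3-[(3R)-3-hydroxy-2,2-dimethyl-5-(pivaloyloxy)chroman-6-yl]-4-oxo-4H-chromen-7-yl pivalate (isoflavone)
Conditions: PhI(OH)OTs (1.2 equiv), MeCN, 80 °C
Reagents that add atoms: none
Why: Oxidative 2,3-aryl migration of a flavanone with Koser's reagent (trivalent iodine): the enol is iodinated at C3, the electron-rich ring B shifts from C2 to C3 as PhI leaves with the ring oxygen stabilising the C2 cation, and loss of H3 gives the isoflavone, so both C2 epimers converge.

Step 9
Reactants: 14 isoflavone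
Product: 16 3-[(3R)-3-hydroxy-2,2-dimethyl-5-(pivaloyloxy)chroman-6-yl]-2H-chromen-7-yl pivalate (isoflav-3-ene), via isoflavan-4-ol mixture 15 (not isolated)
Conditions: NaBH4, THF/EtOH, 0 → 25 °C; then TsOH·H2O (cat.), toluene, 60 °C
Reagents that add atoms: none
Why: Conjugate then carbonyl hydride reduction gives the isoflavan-4-ols, and acid-catalysed E1 dehydration of the oxygen-activated benzylic alcohol gives the conjugated isoflav-3-ene; the 2'-pivalate prevents cyclisation to a pterocarpan and the non-benzylic pyran carbinol does not ionise.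

Step 10
Reactants: 16 isoflav-3-ene
Product: 19 (3R,4S)-3-[(3R)-3,5-dihydroxy-2,2-dimethylchroman-6-yl]chroman-4,7-diol (target), via organoborane 17 (not isolated), via bis-pivalate alcohol 18 (not isolated)
Conditions: IpcBH2 (3 equiv; freed from the (−)-α-pinene-derived (IpcBH2)2·TMEDA with BF3·OEt2), THF, −25 → 0 °C; then NaOH (3 M), H2O2, 0 → 25 °C; then NaOH, MeOH, 40 °C; NH4Cl work-up
Reagents that add atoms: hydrogen peroxide (OO)
Why: Proposed new method: asymmetric hydroboration of an isoflav-3-ene with monoisopinocampheylborane; four-centre syn addition puts boron on the less substituted C4 and hydrogen on C3, so oxidation with retention can only give the 3,4-trans alcohol, and Brown's empirical rule for 1-arylcycloalkenes (the (+)-α-pinene reagent gives (1S,2R)-trans-2-arylcycloalkanols, which maps onto (3S,4R) here) predicts (3R,4S) from the (−)-α-pinene reagent; the closest known reactions are IpcBH2 hydroboration of 1-phenylcyclohexene and racemic BH3 hydroboration of isoflav-3-enes to trans-isoflavan-4-ols; any minor (3S,4R) product is a diastereomer because of the (3R) pyran carbinol and can be separated, and alkaline peroxide then hydroxide cleave both aryl pivalates without acid.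

**Compound list**
1 | resorcinol | Oc1cccc(O)c1 | starting material
2 | N,N-dimethylformamide | CN(C)C=O | starting material
3 | (2,4-dihydroxybenzylidene)dimethyliminium chloride | C[N+](C)=Cc1ccc(O)cc1O.[Cl-] | intermediate
4 | 2,4-dihydroxybenzaldehyde | O=Cc1ccc(O)cc1O | intermediate
5 | 3-methylbut-2-enal | CC(C)=CC=O | starting material
6 | 5-hydroxy-2,2-dimethyl-2H-chromene-6-carbaldehyde | CC1(C)C=Cc2c(O1)ccc(C=O)c2O | intermediate
7 | acetic acid | CC(O)=O | starting material
8 | 1-(2,4-dihydroxyphenyl)ethanone | CC(=O)c1ccc(O)cc1O | intermediate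
9 | (E)-1-(2,4-dihydroxyphenyl)-3-(5-hydroxy-2,2-dimethyl-2H-chromen-6-yl)prop-2-en-1-one | O=C(/C=C/c1ccc2OC(C)(C)C=Cc2c1O)c1ccc(O)cc1O | intermediate
10 | (±)-7-hydroxy-2-(5-hydroxy-2,2-dimethyl-2H-chromen-6-yl)chroman-4-one | CC1(C)C=Cc2c(O1)ccc(C1CC(=O)c3ccc(O)cc3O1)c2O | intermediate
11 | (±)-2-[2,2-dimethyl-5-(pivaloyloxy)-2H-chromen-6-yl]-4-oxochroman-7-yl pivalate | CC1(C)C=Cc2c(O1)ccc(C1CC(=O)c3ccc(OC(=O)C(C)(C)C)cc3O1)c2OC(=O)C(C)(C)C | intermediate
12 | (3R,4R)-3,4-epoxide of 11 on the dimethylpyran ring, C2 epimers of the chromanone | CC1(C)Oc2ccc(C3CC(=O)c4ccc(OC(=O)C(C)(C)C)cc4O3)c(OC(=O)C(C)(C)C)c2[C@H]2O[C@@H]12 | intermediate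
13 | 2-[(3R)-3-hydroxy-2,2-dimethyl-5-(pivaloyloxy)chroman-6-yl]-4-oxochroman-7-yl pivalate, C2 epimers | CC1(C)Oc2ccc(C3CC(=O)c4ccc(OC(=O)C(C)(C)C)cc4O3)c(OC(=O)C(C)(C)C)c2C[C@H]1O | intermediate
14 | 3-[(3R)-3-hydroxy-2,2-dimethyl-5-(pivaloyloxy)chroman-6-yl]-4-oxo-4H-chromen-7-yl pivalate | CC1(C)Oc2ccc(-c3coc4cc(OC(=O)C(C)(C)C)ccc4c3=O)c(OC(=O)C(C)(C)C)c2C[C@H]1O | intermediate
15 | 4-hydroxy-3-[(3R)-3-hydroxy-2,2-dimethyl-5-(pivaloyloxy)chroman-6-yl]chroman-7-yl pivalate, mixture of C3/C4 isomers | CC1(C)Oc2ccc(C3COc4cc(OC(=O)C(C)(C)C)ccc4C3O)c(OC(=O)C(C)(C)C)c2C[C@H]1O | intermediate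
16 | 3-[(3R)-3-hydroxy-2,2-dimethyl-5-(pivaloyloxy)chroman-6-yl]-2H-chromen-7-yl pivalate | CC1(C)Oc2ccc(C3=Cc4ccc(OC(=O)C(C)(C)C)cc4OC3)c(OC(=O)C(C)(C)C)c2C[C@H]1O | intermediate
17 | syn hydroboration adduct of 16: C4–BH(Ipc) trans to the C3 aryl group, pyran carbinol as O–BH(Ipc), Ipc from (−)-α-pinene | CC1(C)Oc2ccc([C@@H]3COc4cc(OC(=O)C(C)(C)C)ccc4[C@H]3B[C@H]3C[C@H]4C[C@@H]([C@@H]3C)C4(C)C)c(OC(=O)C(C)(C)C)c2C[C@H]1OB[C@H]1C[C@H]2C[C@@H]([C@@H]1C)C2(C)C | intermediate
18 | (3R,4S)-4-hydroxy-3-[(3R)-3-hydroxy-2,2-dimethyl-5-(pivaloyloxy)chroman-6-yl]chroman-7-yl pivalate | CC1(C)Oc2ccc([C@@H]3COc4cc(OC(=O)C(C)(C)C)ccc4[C@H]3O)c(OC(=O)C(C)(C)C)c2C[C@H]1O | intermediate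
19 | (3R,4S)-3-[(3R)-3,5-dihydroxy-2,2-dimethylchroman-6-yl]chroman-4,7-diol | CC1(C)Oc2ccc([C@@H]3COc4cc(O)ccc4[C@H]3O)c(O)c2C[C@H]1O | target

**Totals and risks**
Total steps: 10. Longest linear sequence: 9 (steps 1, 2, 4, 5, 6, 7, 8, 9, 10). One protecting-group step goes on and none comes off separately.

Most likely to fail:

Step 4 (unprotected condensation of two polyphenols; low conversion or amine adducts). The fallback sets out from 6 and 8 and comes back at 10. Aldehyde 6 is converted with MOMCl/iPr2NEt into 5-(methoxymethoxy)-2,2-dimethyl-2H-chromene-6-carbaldehyde F1, and ketone 8 with MOMCl/K2CO3 into 1-[2-hydroxy-4-(methoxymethoxy)phenyl]ethanone F2. A standard KOH/EtOH Claisen–Schmidt condensation then gives the 2'-hydroxychalcone bis-MOM ether F3. NaOAc in refluxing EtOH closes it to the flavanone bis-MOM ether F4, and dilute HCl in MeOH at 40 °C removes both MOM groups to give 10.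

Step 8 (flavone by dehydrogenation, α-tosyloxylation or ring contraction instead of aryl migration). The fallback sets out from 13 and comes back at 14. It moves the rearrangement to the pre-formed enol ether under oxythallation. HC(OMe)3/MeOH with catalytic H2SO4 turns 13 into the 4-methoxy-2H-chromene enol ether F5. Thallium trinitrate trihydrate, Tl(NO3)3·3H2O (trivalent thallium), at −10 → 25 °C adds at C3 and triggers the same 1,2-aryl shift, giving the isoflavone dimethyl ketal F6. 1 M HCl hydrolyses this to 14.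

Step 10 (the proposed new step; slow addition to a hindered trisubstituted stilbene-type alkene, or low or reversed facial selectivity). The fallback uses known chemistry, sets out from 14 and comes back at 19. Asymmetric transfer hydrogenation of the isoflavone with RuCl(p-cymene)[(R,R)-TsDPEN] (divalent ruthenium) in HCO2H/Et3N reduces the C=C bond and then the ketone with dynamic kinetic resolution, giving the cis-(3R,4R)-isoflavan-4-ol bis-pivalate F7. Mitsunobu inversion of the benzylic alcohol (4-nitrobenzoic acid, PPh3, DIAD, THF, 0 °C; the hindered pyran carbinol does not react) gives the trans-(3R,4S) 4-nitrobenzoate F8. NaOH in MeOH then cleaves the nitrobenzoate and both pivalates to give 19.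

**Further compounds**
F1 | step 4 | 5-(methoxymethoxy)-2,2-dimethyl-2H-chromene-6-carbaldehyde | CC1(C)C=Cc2c(O1)ccc(C=O)c2OCOC
F2 | step 4 | 1-[2-hydroxy-4-(methoxymethoxy)phenyl]ethanone | CC(=O)c1ccc(OCOC)cc1O
F3 | step 4 | (E)-1-[2-hydroxy-4-(methoxymethoxy)phenyl]-3-[5-(methoxymethoxy)-2,2-dimethyl-2H-chromen-6-yl]prop-2-en-1-one | O=C(/C=C/c1ccc2OC(C)(C)C=Cc2c1OCOC)c1ccc(OCOC)cc1O
F4 | step 4 | (±)-7-(methoxymethoxy)-2-[5-(methoxymethoxy)-2,2-dimethyl-2H-chromen-6-yl]chroman-4-one | CC1(C)C=Cc2c(O1)ccc(C1CC(=O)c3ccc(OCOC)cc3O1)c2OCOC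
F5 | step 8 | 2-[(3R)-3-hydroxy-2,2-dimethyl-5-(pivaloyloxy)chroman-6-yl]-4-methoxy-2H-chromen-7-yl pivalate | CC1(C)Oc2ccc(C3C=C(OC)c4ccc(OC(=O)C(C)(C)C)cc4O3)c(OC(=O)C(C)(C)C)c2C[C@H]1O
F6 | step 8 | 3-[(3R)-3-hydroxy-2,2-dimethyl-5-(pivaloyloxy)chroman-6-yl]-4,4-dimethoxy-4H-chromen-7-yl pivalate | CC1(C)Oc2ccc(C3=COc4cc(OC(=O)C(C)(C)C)ccc4C3(OC)OC)c(OC(=O)C(C)(C)C)c2C[C@H]1O
F7 | step 10 | (3R,4R)-4-hydroxy-3-[(3R)-3-hydroxy-2,2-dimethyl-5-(pivaloyloxy)chroman-6-yl]chroman-7-yl pivalate | CC1(C)Oc2ccc([C@@H]3COc4cc(OC(=O)C(C)(C)C)ccc4[C@@H]3O)c(OC(=O)C(C)(C)C)c2C[C@H]1O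
F8 | step 10 | (3R,4S)-3-[(3R)-3-hydroxy-2,2-dimethyl-5-(pivaloyloxy)chroman-6-yl]-7-(pivaloyloxy)chroman-4-yl 4-nitrobenzoate | CC1(C)Oc2ccc([C@@H]3COc4cc(OC(=O)C(C)(C)C)ccc4[C@H]3OC(=O)c3ccc(cc3)[N+](=O)[O-])c(OC(=O)C(C)(C)C)c2C[C@H]1O
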